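**Plan**
- Target: a (2S,4S)-7,8,4′-trihydroxyflavan (upper unit) bonded from its C4 to C6 of a (2R,3R,4R)-all-cis 7,8,4′-trihydroxyflavan-3,4-diol (lower unit).
- Retrosynthesis: open lower ring C at O1–C2 and take C4–OH back to the ketone; then cut lower ring A at C5–C6 and C4a–C8a; last, cut the bond from upper C4 to the four-carbon chain.
- Enabling feature: lower ring A is a pentasubstituted benzene with three adjacent oxygens (C8a–O1, C8–OH, C7–OH), carbon substituents at C6 (upper C4) and C4a (C4), and its only hydrogen at C5. This is the pattern left by a 1,2,3-trioxygenated 4-alkyl diene (C8a, C8, C7, C6) adding to a terminal ynone (C5, C4a, carbonyl = C4).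
- Forward order: upper ring C by chalcone cyclisation, alkylation at upper C4, lower ring A by [4+2]/aromatisation, lower ring C by Mitsunobu etherification, C4 reduction, global debenzylation.
- Stereochemistry: upper C2 from a Rh-catalysed transfer-hydrogenation kinetic resolution; upper C4 by axial attack on the flavan-4-yl cation, trans to the C2 aryl; lower C3 and C2 from an auxiliary-controlled anti-glycolate aldol (C2 inverted in the Mitsunobu closure); lower C4 by hydride addition anti to the axial 3-benzyloxy group.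

Key step: step 16

Remark on the chemistry: the target SMILES is read as 2,4-trans in the upper unit and 2,3-cis-3,4-cis in the lower unit. Enol ether and ketene acetal geometries that the methods do not fix are left open or drawn as one isomer, because those carbons become aromatic. The facial sense of the aldol in step 12 is assigned from the chelated-enolate model, not from a documented glycolate example.

**Route**

Step 1
Reactants: 1 gallacetophenone
Product: 2 3′,4′-bis(benzyloxy)-2′-hydroxyacetophenone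
Conditions: BnBr (2.1 equiv), K2CO3, acetone, reflux
Reagents that add atoms: benzyl bromide, BrCc1ccccc1
Why: Williamson etherification alkylates the two free phenols, while the 2′-OH stays untouched because it is hydrogen-bonded to the ketone.

Step 2
Reactants: 2 3′,4′-bis(benzyloxy)-2′-hydroxyacetophenone; 3 4-benzyloxybenzaldehyde
Product: 4 (E)-4,3′,4′-tris(benzyloxy)-2′-hydroxychalcone
Conditions: KOH, EtOH/THF, 23 °C; then dilute HCl
Reagents that add atoms: none
Why: Claisen–Schmidt condensation of the methyl ketone with the non-enolisable aldehyde, with dehydration to the (E)-enone.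

Step 3
Reactants: 4 (E)-4,3′,4′-tris(benzyloxy)-2′-hydroxychalcone
Product: 5 racemic 7,8-bis(benzyloxy)-2-(4-benzyloxyphenyl)chroman-4-one
Conditions: NaOAc, EtOH, reflux
Reagents that add atoms: none
Why: Chalcone–flavanone isomerisation (6-endo oxa-Michael addition of the phenoxide) closes upper ring C as the racemate.

Step 4
Reactants: 5 racemic 7,8-bis(benzyloxy)-2-(4-benzyloxyphenyl)chroman-4-one
Product: 6 (2S,4S)-7,8-bis(benzyloxy)-2-(4-benzyloxyphenyl)chroman-4-ol (2,4-cis)
Conditions: Cp*RhCl[(S,S)-TsDPEN] (1 mol%), HCO2H/Et3N, EtOAc, 40 °C, stopped near half conversion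
Reagents that add atoms: none
Why: Noyori-type asymmetric transfer hydrogenation run as a kinetic resolution, in which the (S,S) catalyst forms the 4S carbinol and does so quickly only for the (2S)-ketone (hydride anti to the aryl group), which fixes upper C2; the unreacted (2R)-ketone is separated and can be racemised through chalcone 4 and recycled.

Step 5
Reactants: 7 methyl benzyloxyacetate
Product: 8 methyl 2-benzyloxy-3-oxobutanoate (racemic)
Conditions: LiN(iPr)2 (2 equiv), 7 (2 equiv), THF, −78 °C; AcCl (1 equiv); aq. NH4Cl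
Reagents that add atoms: acetyl chloride, CC(=O)Cl
Why: Crossed Claisen C-acylation of the lithium ester enolate, the second equivalent of enolate taking up the acidic proton of the β-keto ester.

Step 6
Reactants: 8 methyl 2-benzyloxy-3-oxobutanoate
Product: 9 methyl 2-benzyloxy-3-(trimethylsilyloxy)but-2-enoate (E/Z mixture)
Conditions: Me3SiCl, Et3N, toluene, 23 °C
Reagents that add atoms: chlorotrimethylsilane, C[Si](C)(C)Cl
Why: Soft enolisation and O-silylation of the β-keto ester give the silyl enol ether.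

Step 7
Reactants: 9 methyl 2-benzyloxy-3-(trimethylsilyloxy)but-2-enoate
Product: 10 2-benzyloxy-1-methoxy-1,3-bis(trimethylsilyloxy)buta-1,3-diene
Conditions: LiN(iPr)2, THF, −78 °C; Me3SiCl; non-aqueous work-up, used crude
Reagents that add atoms: chlorotrimethylsilane, C[Si](C)(C)Cl
Why: γ-Deprotonation of the vinylogous ester and O-silylation of the dienolate give the 1,3-bis(silyloxy)diene (a silyl ketene acetal).

Step 8
Reactants: 6 (2S,4S)-7,8-bis(benzyloxy)-2-(4-benzyloxyphenyl)chroman-4-ol; 10 2-benzyloxy-1-methoxy-1,3-bis(trimethylsilyloxy)buta-1,3-diene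
Product: 11 methyl 2-benzyloxy-3-oxo-4-[(2S,4S)-7,8-bis(benzyloxy)-2-(4-benzyloxyphenyl)chroman-4-yl]butanoate (2,4-trans flavan, both epimers at C2 of the chain)
Conditions: 10 (2 equiv), Me3SiOTf (0.2 equiv), CH2Cl2, −78 → −40 °C; aq. NaHCO3
Reagents that add atoms: none
Why: Vinylogous Mukaiyama-type SN1 alkylation in which the 4-carbinol ionises to a flavan-4-yl cation stabilised by O1 and the 7-benzyloxy group, and the terminal carbon of the diene attacks it pseudo-axially, anti to the axial C3–H and therefore trans to the equatorial C2 aryl, which sets upper C4.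

Step 9
Reactants: 11 methyl 2-benzyloxy-3-oxo-4-[(2S,4S)-flavan-4-yl]butanoate
Product: 12 methyl 2-benzyloxy-3-(trimethylsilyloxy)-4-[(2S,4S)-7,8-bis(benzyloxy)-2-(4-benzyloxyphenyl)chroman-4-yl]but-2-enoate (E/Z mixture)
Conditions: Me3SiCl, Et3N, toluene, 23 °C
Reagents that add atoms: chlorotrimethylsilane, C[Si](C)(C)Cl
Why: O-Silylation of the enolised β-keto ester, as in step 6, also removes the epimeric chain carbon.

Step 10
Reactants: 12 silyl enol ether of 11
Product: 13 (3Z)-2-benzyloxy-1-methoxy-1,3-bis(trimethylsilyloxy)-4-[(2S,4S)-7,8-bis(benzyloxy)-2-(4-benzyloxyphenyl)chroman-4-yl]buta-1,3-diene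
Conditions: LiN(iPr)2, THF, −78 °C; Me3SiCl; non-aqueous work-up, used crude
Reagents that add atoms: chlorotrimethylsilane, C[Si](C)(C)Cl
Why: γ-Deprotonation and O-silylation as in step 7, the flavanyl group taking the position trans to the substituted C2 of the diene to avoid allylic strain.

Step 11
Reactants: 14 (R)-4-benzyloxazolidin-2-one
Product: 15 (R)-4-benzyl-3-(2-benzyloxyacetyl)oxazolidin-2-one
Conditions: n-BuLi, THF, −78 °C; BnOCH2COCl
Reagents that add atoms: benzyloxyacetyl chloride, O=C(Cl)COCc1ccccc1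
Why: N-Acylation of the lithiated oxazolidinone with the acid chloride.

Step 12
Reactants: 15 (R)-4-benzyl-3-(2-benzyloxyacetyl)oxazolidin-2-one; 3 4-benzyloxybenzaldehyde
Product: 17 (R)-4-benzyl-3-[(2S,3S)-2-benzyloxy-3-(4-benzyloxyphenyl)-3-hydroxypropanoyl]oxazolidin-2-one, via aldol trimethylsilyl ether 16 (not isolated)
Conditions: MgCl2 (0.2 equiv), Et3N (2 equiv), Me3SiCl (1.5 equiv), EtOAc, 23 °C; then aq. citric acid/THF, 0 °C
Reagents that add atoms: none
Why: Magnesium chloride-catalysed direct anti-aldol of an N-acyloxazolidinone with an aromatic aldehyde, in which the chelated (Z)-magnesium enolate is attacked on the face remote from the auxiliary benzyl group (setting 2S) through a boat-like transition state that gives the 2,3-anti (3S) adduct, silylation of the aldolate turning the metal over.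

Step 13
Reactants: 17 anti-aldol adduct
Product: 18 (2S,3S)-2-benzyloxy-3-(4-benzyloxyphenyl)-3-hydroxy-N-methoxy-N-methylpropanamide
Conditions: MeNH(OMe)·HCl, AlMe3, CH2Cl2, −20 → 0 °C; aq. sodium potassium tartrate
Reagents that add atoms: N,O-dimethylhydroxylamine hydrochloride, Cl.CNOC
Why: Aluminium amide transamination of the imide to the Weinreb amide, assisted by the free β-hydroxyl, releases the auxiliary without touching either stereocentre.

Step 14
Reactants: 18 Weinreb amide
Product: 19 (2S,3S)-2-benzyloxy-3-(4-benzyloxyphenyl)-3-(tert-butyldimethylsilyloxy)-N-methoxy-N-methylpropanamide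
Conditions: tBuMe2SiOTf, 2,6-lutidine, CH2Cl2, −78 → 0 °C
Reagents that add atoms: tert-butyldimethylsilyl trifluoromethanesulfonate, CC(C)(C)[Si](C)(C)OS(=O)(=O)C(F)(F)F
Why: Silylation of the hindered secondary alcohol, needed because a free β-hydroxy ynone would cyclise onto the alkyne.

Step 15
Reactants: 19 silylated Weinreb amide
Product: 20 (4S,5S)-4-benzyloxy-5-(4-benzyloxyphenyl)-5-(tert-butyldimethylsilyloxy)pent-1-yn-3-one
Conditions: HC≡CMgBr (3 equiv), THF, −78 → 0 °C; poured into cold 1 M HCl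
Reagents that add atoms: ethynylmagnesium bromide, C#C[Mg]Br
Why: Weinreb ketone synthesis, where the chelated tetrahedral intermediate prevents over-addition and the acidic quench keeps the released amine from adding to the ynone.

Step 16
Reactants: 13 (3Z)-bis(silyloxy)diene carrying the upper flavan; 20 (4S,5S)-ynone (1.3 equiv)
Product: 23 (2S,3S)-2-benzyloxy-1-{3-benzyloxy-2,4-dihydroxy-5-[(2S)-2,4-trans-7,8-bis(benzyloxy)-2-(4-benzyloxyphenyl)chroman-4-yl]phenyl}-3-(4-benzyloxyphenyl)-3-(tert-butyldimethylsilyloxy)propan-1-one, via cyclohexa-1,4-diene cycloadduct 21 (not isolated), via bis(trimethylsilyl) aryl ether 22 (not isolated)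
Conditions: toluene, 0 → 23 °C (45 °C if slow); then 10% aq. citric acid/THF, 0 °C
Reagents that add atoms: none
Why: The diene is an electron-rich 1,1,2,3-tetraoxygenated butadiene with its largest HOMO coefficient at C4 (the carbon bearing the upper flavan, future C6), so this terminus adds to the β-carbon of the ynone (future C5) and the ketene acetal carbon (future C8a) then bonds to the α-carbon (future C4a) in a polarised, asynchronous Diels–Alder reaction. The closest known reaction type is the cycloaddition of 1-alkoxy-1,3-bis(silyloxy)buta-1,3-dienes with acetylenic ketones and esters, followed by loss of the alcohol to give 2-acylphenols. Lower ring A closes as a six-membered carbocycle by this intermolecular [4+2] process; 1,4-elimination of methanol from C8a and C6 of 21 aromatises it, and hydrolysis of the two aryl silyl ethers of 22 leaves the C8a and C7 phenols. No stereocentre is created, since the sp3 carbons C6 and C8a of 21 disappear on aromatisation, and the four existing centres are not touched under neutral, base-free conditions. The step needs regioselectivity (acyl group next to C8a–OH, hydrogen at C5), which the matched polarity of the ketene acetal terminus and the ynone should secure; the (3Z) geometry keeps the flavanyl group outside the s-cis diene so that the reactive conformer is accessible.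

Step 17
Reactants: 23 2,4-dihydroxyaryl ketone
Product: 24 the 4-O-benzyl ether of 23 (benzyl on the phenol para to the ketone, future lower C7–O)
Conditions: BnBr (1.1 equiv), K2CO3 (1.2 equiv), acetone, 23 °C
Reagents that add atoms: benzyl bromide, BrCc1ccccc1
Why: Williamson etherification selective for the more acidic, non-chelated para phenol, the ortho phenol being held by its hydrogen bond to the ketone.

Step 18
Reactants: 24 silyl ether
Product: 25 (2S,3S)-2-benzyloxy-1-{3,4-bis(benzyloxy)-2-hydroxy-5-[(2S)-2,4-trans-flavan-4-yl]phenyl}-3-(4-benzyloxyphenyl)-3-hydroxypropan-1-one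
Conditions: Bu4NF, AcOH, THF, 0 → 23 °C
Reagents that add atoms: none
Why: Fluoride-mediated desilylation, buffered with acetic acid so that the β-hydroxy ketone neither epimerises nor undergoes retro-aldol cleavage.

Step 19
Reactants: 25 β-hydroxy ketone with free ortho phenol
Product: 26 (2R,3S)-3,7,8-tris(benzyloxy)-2-(4-benzyloxyphenyl)-6-[(2S)-2,4-trans-7,8-bis(benzyloxy)-2-(4-benzyloxyphenyl)chroman-4-yl]chroman-4-one (2,3-cis)
Conditions: PPh3, DIAD, THF (0.01 M), 0 → 23 °C
Reagents that add atoms: none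
Why: Intramolecular Mitsunobu etherification, in which the acidic chelated phenol displaces the benzylic oxyphosphonium group in a 6-exo-tet SN2 step with inversion, turning the (3S)-carbinol into lower C2 (R) and closing lower ring C with the 2-aryl and 3-benzyloxy groups cis.

Step 20
Reactants: 26 2,3-cis-3-benzyloxyflavanone
Product: 27 (2R,3R,4R)-3,7,8-tris(benzyloxy)-2-(4-benzyloxyphenyl)-6-[(2S)-2,4-trans-7,8-bis(benzyloxy)-2-(4-benzyloxyphenyl)chroman-4-yl]chroman-4-ol (all-cis)
Conditions: NaBH4, CeCl3·7H2O, MeOH/THF, −40 °C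
Reagents that add atoms: none
Why: Luche reduction, in which hydride adds to the C4 carbonyl anti to the pseudo-axial C3–OBn bond (polar Felkin–Anh and steric approach agree) and places the new hydroxyl cis to it (4R), the cold, weakly basic medium protecting the epimerisable C2 and C3.

Step 21
Reactants: 27 hepta-O-benzyl ether
Product: 28 target, (2S,4S)-7,8,4′-trihydroxyflavan-(4→6)-(2R,3R,4R)-7,8,4′-trihydroxyflavan-3,4-diol
Conditions: H2 (1 atm), Pd(OH)2 on carbon, THF/MeOH, 23 °C, stopped at full debenzylation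
Reagents that add atoms: none
Why: Hydrogenolysis of the seven benzyl ethers under neutral conditions, where aryl and alkyl benzyl ethers cleave faster than the C4 carbinol or the ring C–O bonds.

**Compound list**

1 | gallacetophenone (2′,3′,4′-trihydroxyacetophenone) | CC(=O)c1ccc(O)c(O)c1O | starting material
2 | 3′,4′-bis(benzyloxy)-2′-hydroxyacetophenone | CC(=O)c1ccc(OCc2ccccc2)c(OCc2ccccc2)c1O | intermediate
3 | 4-benzyloxybenzaldehyde | O=Cc1ccc(OCc2ccccc2)cc1 | starting material
4 | (E)-4,3′,4′-tris(benzyloxy)-2′-hydroxychalcone | O=C(/C=C/c1ccc(OCc2ccccc2)cc1)c1ccc(OCc2ccccc2)c(OCc2ccccc2)c1O | intermediate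
5 | racemic 7,8-bis(benzyloxy)-2-(4-benzyloxyphenyl)chroman-4-one | O=C1CC(c2ccc(OCc3ccccc3)cc2)Oc2c1ccc(OCc1ccccc1)c2OCc1ccccc1 | intermediate
6 | (2S,4S)-7,8-bis(benzyloxy)-2-(4-benzyloxyphenyl)chroman-4-ol | O[C@H]1C[C@@H](c2ccc(OCc3ccccc3)cc2)Oc2c1ccc(OCc1ccccc1)c2OCc1ccccc1 | intermediate
7 | methyl benzyloxyacetate | COC(=O)COCc1ccccc1 | starting material
8 | methyl 2-benzyloxy-3-oxobutanoate (racemic) | COC(=O)C(OCc1ccccc1)C(C)=O | intermediate
9 | methyl 2-benzyloxy-3-(trimethylsilyloxy)but-2-enoate (E/Z mixture) | COC(=O)C(OCc1ccccc1)=C(C)O[Si](C)(C)C | intermediate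
10 | 2-benzyloxy-1-methoxy-1,3-bis(trimethylsilyloxy)buta-1,3-diene | COC(O[Si](C)(C)C)=C(OCc1ccccc1)C(=C)O[Si](C)(C)C | intermediate
11 | methyl 2-benzyloxy-3-oxo-4-[(2S,4S)-7,8-bis(benzyloxy)-2-(4-benzyloxyphenyl)chroman-4-yl]butanoate (epimers at chain C2) | COC(=O)C(OCc1ccccc1)C(=O)C[C@@H]1C[C@@H](c2ccc(OCc3ccccc3)cc2)Oc2c1ccc(OCc1ccccc1)c2OCc1ccccc1 | intermediate
12 | methyl 2-benzyloxy-3-(trimethylsilyloxy)-4-[(2S,4S)-flavan-4-yl]but-2-enoate (E/Z mixture) | COC(=O)C(OCc1ccccc1)=C(O[Si](C)(C)C)C[C@@H]1C[C@@H](c2ccc(OCc3ccccc3)cc2)Oc2c1ccc(OCc1ccccc1)c2OCc1ccccc1 | intermediate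
13 | (3Z)-2-benzyloxy-1-methoxy-1,3-bis(trimethylsilyloxy)-4-[(2S,4S)-flavan-4-yl]buta-1,3-diene (one ketene acetal isomer drawn) | CO/C(O[Si](C)(C)C)=C(OCc1ccccc1)/C(O[Si](C)(C)C)=C/[C@@H]1C[C@@H](c2ccc(OCc3ccccc3)cc2)Oc2c1ccc(OCc1ccccc1)c2OCc1ccccc1 | intermediate
14 | (R)-4-benzyloxazolidin-2-one | O=C1OC[C@@H](Cc2ccccc2)N1 | starting material
15 | (R)-4-benzyl-3-(2-benzyloxyacetyl)oxazolidin-2-one | O=C1OC[C@@H](Cc2ccccc2)N1C(=O)COCc1ccccc1 | intermediate
16 | trimethylsilyl ether of aldol adduct 17 | O=C1OC[C@@H](Cc2ccccc2)N1C(=O)[C@@H](OCc1ccccc1)[C@@H](O[Si](C)(C)C)c1ccc(OCc2ccccc2)cc1 | intermediate (not isolated)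
17 | (R)-4-benzyl-3-[(2S,3S)-2-benzyloxy-3-(4-benzyloxyphenyl)-3-hydroxypropanoyl]oxazolidin-2-one | O=C1OC[C@@H](Cc2ccccc2)N1C(=O)[C@@H](OCc1ccccc1)[C@@H](O)c1ccc(OCc2ccccc2)cc1 | intermediate
18 | (2S,3S)-2-benzyloxy-3-(4-benzyloxyphenyl)-3-hydroxy-N-methoxy-N-methylpropanamide | CON(C)C(=O)[C@@H](OCc1ccccc1)[C@@H](O)c1ccc(OCc2ccccc2)cc1 | intermediate
19 | (2S,3S)-2-benzyloxy-3-(4-benzyloxyphenyl)-3-(tert-butyldimethylsilyloxy)-N-methoxy-N-methylpropanamide | CON(C)C(=O)[C@@H](OCc1ccccc1)[C@@H](O[Si](C)(C)C(C)(C)C)c1ccc(OCc2ccccc2)cc1 | intermediate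
20 | (4S,5S)-4-benzyloxy-5-(4-benzyloxyphenyl)-5-(tert-butyldimethylsilyloxy)pent-1-yn-3-one | C#CC(=O)[C@@H](OCc1ccccc1)[C@@H](O[Si](C)(C)C(C)(C)C)c1ccc(OCc2ccccc2)cc1 | intermediate
21 | cyclohexa-1,4-diene cycloadduct (C8a bearing OMe and OSiMe3, C6 sp3; epimers) | C(c5ccccc5)Oc1ccc([C@@H]2C[C@@H](C3C=C(C(=O)[C@@H](OCc5ccccc5)[C@@H](O[Si](C)(C)C(C)(C)C)c4ccc(OCc5ccccc5)cc4)C(OC)(O[Si](C)(C)C)C(OCc5ccccc5)=C3O[Si](C)(C)C)c3ccc(OCc5ccccc5)c(OCc5ccccc5)c3O2)cc1 | intermediate (not isolated)
22 | bis(trimethylsilyl) aryl ether of 23 | C(c5ccccc5)Oc1ccc([C@@H]2C[C@@H](c3cc(C(=O)[C@@H](OCc5ccccc5)[C@@H](O[Si](C)(C)C(C)(C)C)c4ccc(OCc5ccccc5)cc4)c(O[Si](C)(C)C)c(OCc5ccccc5)c3O[Si](C)(C)C)c3ccc(OCc5ccccc5)c(OCc5ccccc5)c3O2)cc1 | intermediate (not isolated)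
23 | 3-benzyloxy-2,4-dihydroxyaryl ketone bearing the upper flavan and the silylated (2S,3S) side chain | C(c5ccccc5)Oc1ccc([C@@H]2C[C@@H](c3cc(C(=O)[C@@H](OCc5ccccc5)[C@@H](O[Si](C)(C)C(C)(C)C)c4ccc(OCc5ccccc5)cc4)c(O)c(OCc5ccccc5)c3O)c3ccc(OCc5ccccc5)c(OCc5ccccc5)c3O2)cc1 | intermediate
24 | 4-O-benzyl ether of 23 (3,4-bis(benzyloxy)-2-hydroxyaryl ketone) | C(c5ccccc5)Oc1ccc([C@@H]2C[C@@H](c3cc(C(=O)[C@@H](OCc5ccccc5)[C@@H](O[Si](C)(C)C(C)(C)C)c4ccc(OCc5ccccc5)cc4)c(O)c(OCc5ccccc5)c3OCc5ccccc5)c3ccc(OCc5ccccc5)c(OCc5ccccc5)c3O2)cc1 | intermediate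
25 | desilylated (2S,3S)-β-hydroxy ketone | C(c5ccccc5)Oc1ccc([C@@H]2C[C@@H](c3cc(C(=O)[C@@H](OCc5ccccc5)[C@@H](O)c4ccc(OCc5ccccc5)cc4)c(O)c(OCc5ccccc5)c3OCc5ccccc5)c3ccc(OCc5ccccc5)c(OCc5ccccc5)c3O2)cc1 | intermediate
26 | (2R,3S)-2,3-cis-3-benzyloxyflavanone bearing the upper flavan at C6 | C(c5ccccc5)Oc1ccc([C@@H]2C[C@@H](c3cc4c(c(OCc5ccccc5)c3OCc5ccccc5)O[C@H](c3ccc(OCc5ccccc5)cc3)[C@H](OCc5ccccc5)C4=O)c3ccc(OCc5ccccc5)c(OCc5ccccc5)c3O2)cc1 | intermediate
27 | (2R,3R,4R)-all-cis hepta-O-benzyl flavan-4-ol | C(c5ccccc5)Oc1ccc([C@@H]2C[C@@H](c3cc4c(c(OCc5ccccc5)c3OCc5ccccc5)O[C@H](c3ccc(OCc5ccccc5)cc3)[C@H](OCc5ccccc5)[C@@H]4O)c3ccc(OCc5ccccc5)c(OCc5ccccc5)c3O2)cc1 | intermediate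
28 | CNP0209379.1 | Oc1ccc([C@@H]2C[C@@H](c3cc4c(c(O)c3O)O[C@H](c3ccc(O)cc3)[C@H](O)[C@@H]4O)c3ccc(O)c(O)c3O2)cc1 | target

**Step count**

Total step count: 21. Longest linear sequence: 13 steps (steps 1–4, 8–10, 16–21).

**Steps most likely to fail**

Step 16. The crowded, fully substituted diene may add too slowly and be desilylated or protonated first, or the addition may stop at an open-chain Michael adduct that does not close and aromatise. The fallback raises the nucleophilicity of the diene by changing the ketene acetal into a ketene N,O-acetal. It sets out from 11, which is heated with dimethylamine in toluene (transamidation through the acylketene) to give the N,N-dimethyl β-keto amide F1. Silylation with Me3SiCl/Et3N and then LiN(iPr)2/Me3SiCl gives the 1-dimethylamino-1,3-bis(trimethylsilyloxy)diene F2. Cycloaddition of F2 with 20, loss of dimethylamine in place of methanol and the same citric acid work-up bring the route back at 23.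

Step 19. The oxyphosphonium group sits on a 4-benzyloxyphenyl carbinol and may ionise, which would erode the configuration at lower C2, or it may eliminate to the enone. The fallback gives up acyclic control of the lower unit and accepts a separation. It sets out from 25, which is oxidised with Dess–Martin periodinane to the 1,3-diketone F3. Acid-catalysed cyclodehydration (TsOH, toluene) gives the 3-benzyloxyflavone F4, and hydrogenolysis over Pd(OH)2 on carbon gives the free flavonol F5. Hydrogenation of F5 over PtO2 in ethanol adds hydrogen to one face of the pyranone ring and gives the all-cis 3,4-diol as two diastereomers, 28 and its lower-unit (2S,3S,4S) isomer F6, which are separated by preparative HPLC; the route comes back at 28.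

Step 8. The acid-sensitive diene 10 may be protodesilylated or attack through its inner carbon, the cation may eliminate to the flav-3-ene, and facial selectivity at upper C4 may be insufficient. The fallback uses a smaller, more robust two-carbon nucleophile and builds the keto ester afterwards. It sets out from 6, which is treated with 1-(tert-butyldimethylsilyloxy)-1-methoxyethene and catalytic Me3SiOTf to give the methyl (2,4-trans-flavan-4-yl)acetate F7. Saponification with LiOH gives the acid F8, and carbonyldiimidazole gives the acyl imidazole F9. Claisen acylation of the lithium enolate of 7 (2 equiv) with F9 brings the route back at 11.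

Further compounds
F1 | step 16 | N,N-dimethyl 2-benzyloxy-3-oxo-4-[(2S,4S)-7,8-bis(benzyloxy)-2-(4-benzyloxyphenyl)chroman-4-yl]butanamide | CN(C)C(=O)C(OCc1ccccc1)C(=O)C[C@@H]1C[C@@H](c2ccc(OCc3ccccc3)cc2)Oc2c1ccc(OCc1ccccc1)c2OCc1ccccc1
F2 | step 16 | (3Z)-2-benzyloxy-1-dimethylamino-1,3-bis(trimethylsilyloxy)-4-[(2S,4S)-flavan-4-yl]buta-1,3-diene | CN(C)C(O[Si](C)(C)C)=C(OCc1ccccc1)/C(O[Si](C)(C)C)=C/[C@@H]1C[C@@H](c2ccc(OCc3ccccc3)cc2)Oc2c1ccc(OCc1ccccc1)c2OCc1ccccc1
F3 | step 19 | 2-benzyloxy-1-aryl-3-(4-benzyloxyphenyl)propane-1,3-dione from 25 | C(c5ccccc5)Oc1ccc([C@@H]2C[C@@H](c3cc(C(=O)C(OCc5ccccc5)C(=O)c4ccc(OCc5ccccc5)cc4)c(O)c(OCc5ccccc5)c3OCc5ccccc5)c3ccc(OCc5ccccc5)c(OCc5ccccc5)c3O2)cc1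
F4 | step 19 | 3,7,8-tris(benzyloxy)-2-(4-benzyloxyphenyl)flavone bearing the upper flavan at C6 | C(c5ccccc5)Oc1ccc([C@@H]2C[C@@H](c3cc4c(c(OCc5ccccc5)c3OCc5ccccc5)oc(-c3ccc(OCc5ccccc5)cc3)c(OCc5ccccc5)c4=O)c3ccc(OCc5ccccc5)c(OCc5ccccc5)c3O2)cc1
F5 | step 19 | 3,7,8,4′-tetrahydroxyflavone bearing the free upper flavan at C6 | Oc1ccc([C@@H]2C[C@@H](c3cc4c(c(O)c3O)oc(-c3ccc(O)cc3)c(O)c4=O)c3ccc(O)c(O)c3O2)cc1
F6 | step 19 | diastereomer of 28 with a (2S,3S,4S) lower unit | Oc1ccc([C@@H]2C[C@@H](c3cc4c(c(O)c3O)O[C@@H](c3ccc(O)cc3)[C@@H](O)[C@H]4O)c3ccc(O)c(O)c3O2)cc1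
F7 | step 8 | methyl 2-[(2S,4S)-7,8-bis(benzyloxy)-2-(4-benzyloxyphenyl)chroman-4-yl]acetate | COC(=O)C[C@@H]1C[C@@H](c2ccc(OCc3ccccc3)cc2)Oc2c1ccc(OCc1ccccc1)c2OCc1ccccc1
F8 | step 8 | 2-[(2S,4S)-7,8-bis(benzyloxy)-2-(4-benzyloxyphenyl)chroman-4-yl]acetic acid | OC(=O)C[C@@H]1C[C@@H](c2ccc(OCc3ccccc3)cc2)Oc2c1ccc(OCc1ccccc1)c2OCc1ccccc1
F9 | step 8 | 1-{2-[(2S,4S)-flavan-4-yl]acetyl}imidazole | O=C(C[C@@H]1C[C@@H](c2ccc(OCc3ccccc3)cc2)Oc2c1ccc(OCc1ccccc1)c2OCc1ccccc1)n1ccnc1
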